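**Retrosynthetic overview**

1. Quinone numbering used here: C1 is the carbonyl carbon between C2 (OMe) and C6 (side chain), C4 the carbonyl carbon between C3–H and C5–H; the last event is oxidation of the corresponding hydroquinone.
2. Enabling feature: in the six-membered ring the oxygen-bearing carbons C1 and C4 are para, C4 is flanked by two unsubstituted CH carbons, and C2–C3 is an enol-ether unit C(OMe)=CH. This is the imprint of a hydroxy-dienylketene, so the ring bond C3–C4 is cut back to a ketene carbon (C4) and the CH2 end of a 1-methoxyvinyl group (6π electrocyclization in the forward sense).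
3. The dienylketene is the 4π ring-opened form of a 4-hydroxy-4-(1-methoxyvinyl)cyclobut-2-enone that already holds C4, C5, C6 and C1; it is disconnected at C1–C2 to 1-methoxyvinyllithium and a 3-alkylcyclobutene-1,2-dione.
4. The dione comes from a [2+2] cycloaddition of dichloroketene (its carbonyl carbon becomes C4, its CCl2 carbon C1) with heptadec-16-ynoic acid as its tert-butyl ester (C5, C6 and the whole side chain), made from 15-bromopentadecanoic acid and lithium acetylide.
5. Ring order: the four-membered ring first (step 3), the six-membered quinone ring last (step 6); no protecting group remains after step 4.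

Key step: step 6

Remark: the target is achiral; the only stereocentre on the route (the carbinol carbon of the racemic hydroxycyclobutenone) is destroyed in the key step, and 15-bromopentadecanoic acid is taken as a commercial starting material.

**Route**

Step 1
Reactants: 1 15-bromopentadecanoic acid; 2 lithium acetylide–ethylenediamine complex (LiC≡CH·H2NCH2CH2NH2)
Product: 3 heptadec-16-ynoic acid
Conditions: 2 (3 equiv), DMSO, 10 °C → rt; aq. HCl work-up
Reagents that add atoms: none
Why: SN2 alkylation of lithium acetylide by the primary bromide in DMSO, the carboxylate formed by the first equivalent being inert, as in the standard preparation of ω-alkynoic acids from ω-bromo acids.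

Step 2
Reactants: 3 heptadec-16-ynoic acid
Product: 4 tert-butyl heptadec-16-ynoate
Conditions: isobutene (excess), H2SO4 (cat.), CH2Cl2, −20 °C → rt, sealed tube
Reagents that add atoms: isobutene (2-methylpropene), CC(C)=C
Why: acid-catalysed addition of the carboxylic acid to isobutene (tert-butyl esterification) masks the acid against acylation by trichloroacetyl chloride in step 3, with an ester that is removed without a separate step in step 4.

Step 3
Reactants: 4 tert-butyl heptadec-16-ynoate; 5 trichloroacetyl chloride
Product: 6 tert-butyl 15-(4,4-dichloro-3-oxocyclobut-1-en-1-yl)pentadecanoate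
Conditions: 5 (2 equiv, slow addition), Zn–Cu couple, Et2O/DME, rt
Reagents that add atoms: none
Why: [2+2] cycloaddition of dichloroketene (from reductive dechlorination of 5 by zinc) with a terminal alkyne, in which the ketene carbonyl carbon bonds to the terminal CH so that the chain sits at C3 of the 4,4-dichlorocyclobutenone, as established for simple 1-alkynes; DME holds ZnCl2 so that the ester and the product should survive.

Step 4
Reactants: 6 tert-butyl 15-(4,4-dichloro-3-oxocyclobut-1-en-1-yl)pentadecanoate
Product: 8 15-(3,4-dioxocyclobut-1-en-1-yl)pentadecanoic acid, via dichlorocyclobutenone acid 7 (not isolated)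
Conditions: conc. H2SO4, 0 → 50 °C; then poured onto ice
Reagents that add atoms: water, O
Why: acidolysis cleaves the tert-butyl ester (AAL1) and ionises the allylic gem-dichloride to a chloro-oxocyclobutenyl cation that takes up water at the chlorine-bearing carbon and loses HCl, the known acid hydrolysis of 4,4-dichlorocyclobutenones to cyclobutenediones (a 2,4-dichloro isomer formed by chlorine shift passes through the same cation to the same dione).

Step 5
Reactants: 8 15-(3,4-dioxocyclobut-1-en-1-yl)pentadecanoic acid; 9 methyl vinyl ether
Product: 10 (±)-15-[4-hydroxy-4-(1-methoxyethenyl)-3-oxocyclobut-1-en-1-yl]pentadecanoic acid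
Conditions: 9 (3 equiv), t-BuLi (2.3 equiv), THF, −78 → 0 °C (gives 1-methoxyvinyllithium, 2.2 equiv); transferred into 8, THF, −78 °C; sat. aq. NH4Cl, −78 → 0 °C
Reagents that add atoms: none
Why: 1,2-addition of an alkenyllithium to a cyclobutenedione, expected next to the alkyl-bearing carbon because that carbonyl is only cross-conjugated whereas the CH-flanked carbonyl is a β-alkyl enone carbonyl deactivated by vinylogous donation (the bias seen in 2-alkylmaleic anhydrides and imides and, more strongly, in 3-alkoxycyclobutenediones); the first equivalent is consumed by the carboxylic acid, whose lithium salt is inert at −78 °C, and the new stereocentre is formed racemic and erased in step 6.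

Step 6
Reactants: 10 (±)-15-[4-hydroxy-4-(1-methoxyethenyl)-3-oxocyclobut-1-en-1-yl]pentadecanoic acid
Product: 14 15-(5-methoxy-3,6-dioxocyclohexa-1,4-dien-1-yl)pentadecanoic acid, via dienylketene 11 (not isolated), via cyclohexadienone 12 (not isolated), via hydroquinone 13 (not isolated)
Conditions: PhMe (0.02 M, degassed), 110 °C, Ar; then FeCl3 (2.2 equiv), EtOAc/H2O, rt
Reagents that add atoms: none
Why: Heating opens the cyclobutenone by conrotatory 4π electrocyclic cleavage of the C(=O)–C(OH) bond with the hydroxyl turning outward, so that dienylketene 11 has the 1-methoxyvinyl group cis to the ketene, and a thermal disrotatory 6π electrocyclization then joins the ketene carbon to the CH2 terminus of the enol ether. The closest known reaction type is the Moore rearrangement, the ring expansion of 4-alkenyl-4-hydroxycyclobutenones to hydroquinones and quinones. The six-membered ring is closed by this 6π electrocyclization, dienone 12 aromatises by enolisation to hydroquinone 13, and FeCl3 oxidises 13 to the quinone in the same flask. No stereocentre is formed and the one in 10 is destroyed. The selectivity needed is torquoselectivity (alkenyl inward), secured by the strong outward preference of the donor OH group on the breaking carbon, while the substitution pattern is fixed by connectivity, since the ketene carbon becomes the CH-flanked carbonyl and the carbinol carbon becomes the carbonyl between C–OMe and C–alkyl. At high dilution the intramolecular pericyclic steps should outrun capture of the ketene by the remote carboxylic acid.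

**Compound list**

1 | 15-bromopentadecanoic acid | BrCCCCCCCCCCCCCCC(=O)O | starting material
2 | lithium acetylide–ethylenediamine complex | [Li]C#C.NCCN | starting material
3 | heptadec-16-ynoic acid | C#CCCCCCCCCCCCCCCC(=O)O | intermediate
4 | tert-butyl heptadec-16-ynoate | C#CCCCCCCCCCCCCCCC(=O)OC(C)(C)C | intermediate
5 | trichloroacetyl chloride | ClC(=O)C(Cl)(Cl)Cl | starting material
6 | tert-butyl 15-(4,4-dichloro-3-oxocyclobut-1-en-1-yl)pentadecanoate | O=C1C=C(CCCCCCCCCCCCCCC(=O)OC(C)(C)C)C1(Cl)Cl | intermediate
7 | 15-(4,4-dichloro-3-oxocyclobut-1-en-1-yl)pentadecanoic acid (dichlorocyclobutenone acid, not isolated) | O=C1C=C(CCCCCCCCCCCCCCC(=O)O)C1(Cl)Cl | intermediate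
8 | 15-(3,4-dioxocyclobut-1-en-1-yl)pentadecanoic acid | O=C1C=C(CCCCCCCCCCCCCCC(=O)O)C1=O | intermediate
9 | methyl vinyl ether | COC=C | starting material
10 | (±)-15-[4-hydroxy-4-(1-methoxyethenyl)-3-oxocyclobut-1-en-1-yl]pentadecanoic acid (racemic) | O=C1C=C(CCCCCCCCCCCCCCC(=O)O)C1(O)C(=C)OC | intermediate
11 | (3E)-3-(14-carboxytetradecyl)-4-hydroxy-5-methoxyhexa-1,3,5-trien-1-one (dienylketene, ketene and 1-methoxyvinyl cis, not isolated) | O=C=C/C(CCCCCCCCCCCCCCC(=O)O)=C(/O)C(=C)OC | intermediate
12 | 15-(6-hydroxy-5-methoxy-3-oxocyclohexa-1,5-dien-1-yl)pentadecanoic acid (cyclohexadienone, not isolated) | O=C1CC(OC)=C(O)C(CCCCCCCCCCCCCCC(=O)O)=C1 | intermediate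
13 | 15-(2,5-dihydroxy-3-methoxyphenyl)pentadecanoic acid (hydroquinone, not isolated) | COc1cc(O)cc(CCCCCCCCCCCCCCC(=O)O)c1O | intermediate
14 | 15-(5-methoxy-3,6-dioxocyclohexa-1,4-dien-1-yl)pentadecanoic acid | COC1=CC(=O)C=C(CCCCCCCCCCCCCCC(=O)O)C1=O | target

**Step count and risks**

Total step count: 6. Longest linear sequence: 6 steps (from 1).

Steps most likely to fail, riskiest first:

Step 5. Process at risk: attack of the lithium reagent at the CH-flanked carbonyl instead of the carbonyl next to the alkyl-bearing carbon, which would carry the side chain to the wrong ring position after step 6, and γ-deprotonation of the dione. The fallback fixes the regiochemistry by cross-coupling at a carbon whose position is set by the ketene cycloaddition, with no carbonyl addition; it sets out from 6. Removal of one chlorine with Zn dust, AcOH and TMEDA in EtOH at 0 °C should give tert-butyl 15-(4-chloro-3-oxocyclobut-1-en-1-yl)pentadecanoate F1. Stille coupling with tributyl(1-methoxyvinyl)stannane (PdCl2(PhCN)2, tri(2-furyl)phosphine, dioxane, 50 → 100 °C) should give tert-butyl 15-[4-(1-methoxyethenyl)-3-oxocyclobut-1-en-1-yl]pentadecanoate F2. F2 is not isolated: it opens to the dienylketene and closes the same ring bond by 6π electrocyclization to tert-butyl 15-(3-hydroxy-5-methoxyphenyl)pentadecanoate F3. Oxidation para to the hydroxyl with (KSO3)2NO (Fremy's salt) in KH2PO4-buffered aqueous acetone should give tert-butyl 15-(5-methoxy-3,6-dioxocyclohexa-1,4-dien-1-yl)pentadecanoate F4, and TFA in CH2Cl2 removes the tert-butyl group. The fallback comes back to the route at 14.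

Step 6. Process at risk: proton-catalysed loss of the enol ether or ionisation of the tertiary carbinol, brought about by the free carboxylic acid at 110 °C, and capture of the ketene by that acid, all in competition with the pericyclic cascade. The fallback runs the rearrangement on a fully capped, aprotic substrate (the 4-silyloxy variant of the ring expansion); it sets out from 10. N,O-bis(trimethylsilyl)acetamide in CH2Cl2 at rt should give trimethylsilyl 15-[4-(1-methoxyethenyl)-3-oxo-4-(trimethylsilyloxy)cyclobut-1-en-1-yl]pentadecanoate F5. Heating in toluene at 110 °C should give trimethylsilyl 15-[5-hydroxy-3-methoxy-2-(trimethylsilyloxy)phenyl]pentadecanoate F6. Mild acidic hydrolysis (AcOH, THF/H2O, under argon) removes both silyl groups, and the fallback comes back to the route at 13, which is oxidised with FeCl3 as in the second half of step 6.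

Step 4. Process at risk: sulfonation or charring in warm concentrated acid, hydrolytic opening of the strained dione during the aqueous quench, or stalling at a chloro-hydroxy-cyclobutenone. The fallback makes the dione directly from the alkyne by double carbonylation, with no halogenated ring and no strong mineral acid; it sets out from 4. Treatment with the hydridoiron carbonyl reagent made from Fe(CO)5, NaBH4 and AcOH in THF, followed by oxidation with CuCl2·2H2O, a known conversion of alkynes into cyclobutenediones, should give tert-butyl 15-(3,4-dioxocyclobut-1-en-1-yl)pentadecanoate F7. TFA in CH2Cl2 at rt cleaves the ester, and the fallback comes back to the route at 8.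

**Further compounds**

F1 | step 5 | tert-butyl 15-(4-chloro-3-oxocyclobut-1-en-1-yl)pentadecanoate | O=C1C=C(CCCCCCCCCCCCCCC(=O)OC(C)(C)C)C1Cl
F2 | step 5 | tert-butyl 15-[4-(1-methoxyethenyl)-3-oxocyclobut-1-en-1-yl]pentadecanoate | O=C1C=C(CCCCCCCCCCCCCCC(=O)OC(C)(C)C)C1C(=C)OC
F3 | step 5 | tert-butyl 15-(3-hydroxy-5-methoxyphenyl)pentadecanoate | COc1cc(O)cc(CCCCCCCCCCCCCCC(=O)OC(C)(C)C)c1
F4 | step 5 | tert-butyl 15-(5-methoxy-3,6-dioxocyclohexa-1,4-dien-1-yl)pentadecanoate | COC1=CC(=O)C=C(CCCCCCCCCCCCCCC(=O)OC(C)(C)C)C1=O
F5 | step 6 | trimethylsilyl 15-[4-(1-methoxyethenyl)-3-oxo-4-(trimethylsilyloxy)cyclobut-1-en-1-yl]pentadecanoate | O=C1C=C(CCCCCCCCCCCCCCC(=O)O[Si](C)(C)C)C1(O[Si](C)(C)C)C(=C)OC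
F6 | step 6 | trimethylsilyl 15-[5-hydroxy-3-methoxy-2-(trimethylsilyloxy)phenyl]pentadecanoate | COc1cc(O)cc(CCCCCCCCCCCCCCC(=O)O[Si](C)(C)C)c1O[Si](C)(C)C
F7 | step 4 | tert-butyl 15-(3,4-dioxocyclobut-1-en-1-yl)pentadecanoate | O=C1C=C(CCCCCCCCCCCCCCC(=O)OC(C)(C)C)C1=O
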